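## Retrosynthetic overview

1. Calbistrin D (35) ⇒ desilylation and Stille coupling at C7–C8 of the tetraene ⇒ bicyclic vinyl iodide 28 + stannyl trienoic acid 33 (which carries the 4Z bond, from (Z)-3-methylpent-2-en-4-yn-1-ol).
2. 28 ⇒ acyclic dienyne 27 by one Ru-catalysed ene–yne–ene metathesis cascade. Ring A (C1–C4, C4a, C8a) closes first by enyne RCM from the unhindered vinyl group; ring B (C4a–C8, C8a) closes second by RCM of the resulting vinyl carbene onto the vinyl carbinol.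
3. 27 ⇒ hydroxymethylation of the Yamaguchi ester of hydroxy ketone 15 with iodo acid 23 (Evans Mg anti-aldol).
4. 15 ⇒ γ-lactone template 11: enolate acylation anti to the alkyne (sets C8), chelation-controlled vinyl addition (sets C7), MeLi opening.
5. 11 ⇒ Marshall Pd/Zn propargylation of (S)-3-methylpent-4-enal 5 (Ir allylic alkylation) with the Evans-aldol-derived mesylate 9 (sets C1 and C8a).

Assumption: the SMILES is read as the (2E,4Z,6E,8E)-tetraene with a 10R,11S (anti) pair and a (1S,3S,7R,8R,8aS) hexahydronaphthalene; (E)-crotyl methyl carbonate and the (Z)-isomer of 3-methylpent-2-en-4-yn-1-ol are taken as catalogue chemicals.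

## Route

Step 1
Reactants: 1 dimethyl malonate; 2 (E)-but-2-en-1-yl methyl carbonate
Product: 3 dimethyl 2-[(2R)-but-3-en-2-yl]malonate
Conditions: [Ir(cod)Cl]2 (2 mol %), Feringa-type phosphoramidite (4 mol %, enantiomer giving the R adduct), TBD (cat.), THF, rt
Reagents that add atoms: none
Why: Ir-catalysed asymmetric allylic alkylation; branched-selective attack of malonate on the Ir–π-crotyl complex sets the methyl-bearing centre (later C3) under ligand control.

Step 2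
Reactants: 3 dimethyl 2-[(2R)-but-3-en-2-yl]malonate
Product: 4 methyl (3S)-3-methylpent-4-enoate
Conditions: NaCl, H2O, DMSO, 155 °C
Reagents that add atoms: none
Why: Krapcho dealkoxycarbonylation removes one ester; the stereocentre is β to the carbonyl and is not touched.

Step 3
Reactants: 4 methyl (3S)-3-methylpent-4-enoate
Product: 5 (3S)-3-methylpent-4-enal
Conditions: DIBAL-H (1.05 equiv), CH2Cl2, −78 °C; Rochelle salt
Reagents that add atoms: none
Why: DIBAL-H partial reduction stops at the aluminium hemiacetal at −78 °C and gives the aldehyde on work-up.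

Step 4
Reactants: 6 (4S)-4-benzyl-3-propanoyl-1,3-oxazolidin-2-one; 7 3-(trimethylsilyl)prop-2-ynal
Product: 8 (4S)-4-benzyl-3-[(2S,3S)-3-hydroxy-2-methyl-5-(trimethylsilyl)pent-4-ynoyl]-1,3-oxazolidin-2-one
Conditions: Bu2BOTf, iPr2NEt, CH2Cl2, −78 → 0 °C; pH 7 buffer, MeOH, H2O2
Reagents that add atoms: none
Why: Evans boron syn-aldol; the Z-boron enolate reacts through a Zimmerman–Traxler chair on the face set by the auxiliary, fixing the propargylic carbinol as 3S.

Step 5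
Reactants: 8 (4S)-4-benzyl-3-[(2S,3S)-3-hydroxy-2-methyl-5-(trimethylsilyl)pent-4-ynoyl]-1,3-oxazolidin-2-one
Product: 9 (4S)-4-benzyl-3-[(2S,3S)-2-methyl-3-(methylsulfonyloxy)-5-(trimethylsilyl)pent-4-ynoyl]-1,3-oxazolidin-2-one
Conditions: MsCl, Et3N, CH2Cl2, −78 → −20 °C
Reagents that add atoms: methanesulfonyl chloride, CS(=O)(=O)Cl
Why: O-sulfonylation with retention gives the propargylic mesylate; kept cold to avoid E1cB loss of mesylate.

Step 6
Reactants: 9 (4S)-4-benzyl-3-[(2S,3S)-2-methyl-3-(methylsulfonyloxy)-5-(trimethylsilyl)pent-4-ynoyl]-1,3-oxazolidin-2-one; 5 (3S)-3-methylpent-4-enal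
Product: 11 (3S,4R,5S)-3-methyl-5-[(2S)-2-methylbut-3-en-1-yl]-4-[(trimethylsilyl)ethynyl]oxolan-2-one, via hydroxy imide 10 (not isolated)
Conditions: Pd(OAc)2 (5 mol %), PPh3 (5 mol %), Et2Zn (3 equiv), THF, −78 → −20 °C; aq NH4Cl; then DBU (0.2 equiv), CH2Cl2, rt
Reagents that add atoms: none
Why: Marshall propargylation; anti-SN2′ oxidative addition of Pd(0), transmetalation to an axially chiral allenylzinc and cyclic SE2′ addition to 5 give the anti homopropargylic alcohol with the new C–C bond anti to the departed mesylate (sets C8a and C1), after which the alkoxide lactonises onto the imide and releases the auxiliary.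

Step 7
Reactants: 11 (3S,4R,5S)-3-methyl-5-[(2S)-2-methylbut-3-en-1-yl]-4-[(trimethylsilyl)ethynyl]oxolan-2-one
Product: 12 (3R,4R,5S)-3-acetyl-3-methyl-5-[(2S)-2-methylbut-3-en-1-yl]-4-[(trimethylsilyl)ethynyl]oxolan-2-one
Conditions: LDA (commercial, 1.15 equiv), THF, −78 °C; enolate added to AcCl (1.5 equiv), −78 °C
Reagents that add atoms: acetyl chloride, CC(=O)Cl
Why: Claisen-type C-acylation of the lactone lithium enolate occurs on the face opposite the cis-disposed alkynyl and alkyl groups, setting the quaternary centre (C8) with acetyl trans to the alkyne.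

Step 8
Reactants: 12 (3R,4R,5S)-3-acetyl-3-methyl-5-[(2S)-2-methylbut-3-en-1-yl]-4-[(trimethylsilyl)ethynyl]oxolan-2-one
Product: 14 (3R,4S,5S)-4-ethynyl-3-[(2R)-2-hydroxybut-3-en-2-yl]-3-methyl-5-[(2S)-2-methylbut-3-en-1-yl]oxolan-2-one, via TMS-alkynyl carbinol 13 (not isolated)
Conditions: MgBr2·OEt2 (1.5 equiv), CH2Cl2, −78 °C; vinylMgBr (1.3 equiv); AcOH quench at −78 °C; then TBAF/AcOH (1:1, 1.5 equiv), THF, 0 °C
Reagents that add atoms: vinylmagnesium bromide, C=C[Mg]Br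
Why: Cram-chelate Grignard addition; Mg bridges the ketone and lactone carbonyls and the vinyl group attacks from the side of the small methyl substituent of the quaternary carbon, setting the tertiary carbinol (C7), after which buffered fluoride removes the alkynyl TMS group.

Step 9
Reactants: 14 (3R,4S,5S)-4-ethynyl-3-[(2R)-2-hydroxybut-3-en-2-yl]-3-methyl-5-[(2S)-2-methylbut-3-en-1-yl]oxolan-2-one
Product: 15 (3R,4S,5S,7S)-4-ethynyl-5-hydroxy-3-[(2R)-2-hydroxybut-3-en-2-yl]-3,7-dimethylnon-8-en-2-one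
Conditions: MeLi (3.3 equiv), THF, −78 °C; aq NH4Cl at −78 °C
Reagents that add atoms: methyllithium, [Li]C
Why: Mono-addition of MeLi to the lactone; the lithium hemiketal is stable at −78 °C and collapses on work-up to the methyl ketone (in equilibrium with its lactol), freeing the C1 hydroxyl.

Step 10
Reactants: 16 prop-2-yn-1-ol
Product: 17 (2E)-3-iodo-2-methylprop-2-en-1-ol
Conditions: Cp2ZrCl2 (0.25 equiv), Me3Al (3 equiv), CH2Cl2, 0 °C → rt; then I2, THF, −30 → 0 °C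
Reagents that add atoms: trimethylaluminium, C[Al](C)C; iodine, II
Why: Negishi Zr-catalysed carboalumination adds Me–Al syn across the alkyne with Al at the terminus, and iodinolysis with retention gives the E-iodoalkene.

Step 11
Reactants: 17 (2E)-3-iodo-2-methylprop-2-en-1-ol
Product: 18 (2E)-3-iodo-2-methylprop-2-enal
Conditions: MnO2 (15 equiv), CH2Cl2, rt
Reagents that add atoms: none
Why: MnO2 oxidises the allylic alcohol selectively without touching the vinyl iodide or its geometry.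

Step 12
Reactants: 19 (4R)-4-benzyl-3-propanoyl-1,3-oxazolidin-2-one; 18 (2E)-3-iodo-2-methylprop-2-enal
Product: 21 (4R)-4-benzyl-3-[(2S,3R,4E)-3-hydroxy-5-iodo-2,4-dimethylpent-4-enoyl]-1,3-oxazolidin-2-one, via O-TMS aldol 20 (not isolated)
Conditions: MgCl2 (20 mol %), Et3N (2 equiv), TMSCl (1.5 equiv), EtOAc, rt; then TFA (cat.), MeOH
Reagents that add atoms: none
Why: Evans MgCl2-catalysed anti-aldol of a non-enolisable enal; the chelated Z-magnesium enolate reacts on the face opposite the benzyl group to give the 2S,3R anti adduct (side-chain C11 and C10), with TMSCl turning the catalyst over.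

Step 13
Reactants: 21 (4R)-4-benzyl-3-[(2S,3R,4E)-3-hydroxy-5-iodo-2,4-dimethylpent-4-enoyl]-1,3-oxazolidin-2-one
Product: 22 (4R)-4-benzyl-3-[(2S,3R,4E)-3-[(tert-butyldimethylsilyl)oxy]-5-iodo-2,4-dimethylpent-4-enoyl]-1,3-oxazolidin-2-one
Conditions: TBSOTf, 2,6-lutidine, CH2Cl2, −78 → 0 °C
Reagents that add atoms: tert-butyldimethylsilyl trifluoromethanesulfonate, CC(C)(C)[Si](C)(C)OS(=O)(=O)C(F)(F)F
Why: Silyl triflate O-silylation protects the β-hydroxyl and blocks retro-aldol during auxiliary removal.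

Step 14
Reactants: 22 (4R)-4-benzyl-3-[(2S,3R,4E)-3-[(tert-butyldimethylsilyl)oxy]-5-iodo-2,4-dimethylpent-4-enoyl]-1,3-oxazolidin-2-one
Product: 23 (2S,3R,4E)-3-[(tert-butyldimethylsilyl)oxy]-5-iodo-2,4-dimethylpent-4-enoic acid
Conditions: LiOH, 30 % H2O2, THF/H2O, 0 °C; Na2SO3; 1 M HCl to pH 3
Reagents that add atoms: hydrogen peroxide (as LiOOH), OO
Why: Evans LiOOH hydrolysis cleaves the exocyclic imide carbonyl selectively without epimerising the α-centre.

Step 15
Reactants: 23 (2S,3R,4E)-3-[(tert-butyldimethylsilyl)oxy]-5-iodo-2,4-dimethylpent-4-enoic acid; 15 (3R,4S,5S,7S)-4-ethynyl-5-hydroxy-3-[(2R)-2-hydroxybut-3-en-2-yl]-3,7-dimethylnon-8-en-2-one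
Product: 25 (3R,4S,5S,7S)-4-ethynyl-3-[(2R)-2-hydroxybut-3-en-2-yl]-3,7-dimethyl-2-oxonon-8-en-5-yl (2S,3R,4E)-3-[(tert-butyldimethylsilyl)oxy]-5-iodo-2,4-dimethylpent-4-enoate, via mixed anhydride 24 (not isolated)
Conditions: 2,4,6-trichlorobenzoyl chloride, Et3N, THF, rt; then 15, DMAP, toluene, rt
Reagents that add atoms: none
Why: Yamaguchi esterification; only the secondary C1 hydroxyl of the open hydroxy ketone is acylated, the tertiary carbinol and the lactol hydroxyl being unreactive.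

Step 16
Reactants: 25 (3R,4S,5S,7S)-4-ethynyl-3-[(2R)-2-hydroxybut-3-en-2-yl]-3,7-dimethyl-2-oxonon-8-en-5-yl (2S,3R,4E)-3-[(tert-butyldimethylsilyl)oxy]-5-iodo-2,4-dimethylpent-4-enoate
Product: 27 (4R,5S,6S,8S)-5-ethynyl-1-hydroxy-4-[(2R)-2-hydroxybut-3-en-2-yl]-4,8-dimethyl-3-oxodec-9-en-6-yl (2S,3R,4E)-3-[(tert-butyldimethylsilyl)oxy]-5-iodo-2,4-dimethylpent-4-enoate, via bis-silyl enol ether 26 (not isolated)
Conditions: TMSOTf (3 equiv), Et3N (4 equiv), CH2Cl2, 0 °C; concentrate; 37 % aq HCHO, Yb(OTf)3 (20 mol %), THF, rt; 1 M HCl work-up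
Reagents that add atoms: formaldehyde, C=O
Why: Soft enolisation of the methyl ketone (its only enolisable position; the ester is not silylated) followed by Kobayashi aqueous Mukaiyama aldol with formaldehyde gives the β-hydroxy ketone, and the acidic work-up removes the tertiary O-TMS group.

Step 17
Reactants: 27 (4R,5S,6S,8S)-5-ethynyl-1-hydroxy-4-[(2R)-2-hydroxybut-3-en-2-yl]-4,8-dimethyl-3-oxodec-9-en-6-yl (2S,3R,4E)-3-[(tert-butyldimethylsilyl)oxy]-5-iodo-2,4-dimethylpent-4-enoate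
Product: 28 (1S,3S,7R,8R,8aS)-7-hydroxy-8-(3-hydroxypropanoyl)-3,7,8-trimethyl-1,2,3,7,8,8a-hexahydronaphthalen-1-yl (2S,3R,4E)-3-[(tert-butyldimethylsilyl)oxy]-5-iodo-2,4-dimethylpent-4-enoate
Conditions: Hoveyda–Grubbs II (10 mol %, two portions), ethylene (1 atm), toluene (5 mM), 70 °C
Reagents that add atoms: none
Why: Tandem ring-closing ene–yne–ene metathesis (Grubbs dienyne cascade); Ru loads on the unhindered C4 vinyl group, exo enyne RCM closes ring A and gives the C5 vinyl carbene, and this closes ring B onto the hindered vinyl carbinol. The C4=C4a–C5=C6 diene is delivered directly and no stereocentre is created or touched; the trisubstituted vinyl iodide is inert.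

Step 18
Reactants: 29 (2Z)-3-methylpent-2-en-4-yn-1-ol
Product: 30 (2Z,4E)-3-methyl-5-(tributylstannyl)penta-2,4-dien-1-ol
Conditions: Bu3SnH (1.2 equiv), PdCl2(PPh3)2 (2 mol %), THF, 0 °C
Reagents that add atoms: tributyltin hydride, CCCC[SnH](CCCC)CCCC
Why: Pd-catalysed syn hydrostannation of the terminal alkyne places tin at the terminus and gives the E-vinylstannane; the Z-trisubstituted alkene is untouched.

Step 19
Reactants: 30 (2Z,4E)-3-methyl-5-(tributylstannyl)penta-2,4-dien-1-ol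
Product: 31 (2Z,4E)-3-methyl-5-(tributylstannyl)penta-2,4-dienal
Conditions: MnO2, CH2Cl2, rt, dark
Reagents that add atoms: none
Why: Neutral MnO2 allylic oxidation keeps the 2Z geometry and the C–Sn bond.

Step 20
Reactants: 31 (2Z,4E)-3-methyl-5-(tributylstannyl)penta-2,4-dienal; 32 2-(diethoxyphosphoryl)acetic acid
Product: 33 (2E,4Z,6E)-5-methyl-7-(tributylstannyl)hepta-2,4,6-trienoic acid
Conditions: 32, n-BuLi (2.05 equiv), THF, −78 → 0 °C; then 31, −78 °C → rt; cold dilute HCl to pH 4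
Reagents that add atoms: none
Why: Horner–Wadsworth–Emmons olefination with the phosphonoacetate dianion gives the E-enoic acid directly, so no ester has to be cleaved later.

Step 21
Reactants: 28 (1S,3S,7R,8R,8aS)-7-hydroxy-8-(3-hydroxypropanoyl)-3,7,8-trimethyl-1,2,3,7,8,8a-hexahydronaphthalen-1-yl (2S,3R,4E)-3-[(tert-butyldimethylsilyl)oxy]-5-iodo-2,4-dimethylpent-4-enoate; 33 (2E,4Z,6E)-5-methyl-7-(tributylstannyl)hepta-2,4,6-trienoic acid
Product: 34 (2E,4Z,6E,8E,10R,11S)-10-[(tert-butyldimethylsilyl)oxy]-12-{[(1S,3S,7R,8R,8aS)-7-hydroxy-8-(3-hydroxypropanoyl)-3,7,8-trimethyl-1,2,3,7,8,8a-hexahydronaphthalen-1-yl]oxy}-5,9,11-trimethyl-12-oxododeca-2,4,6,8-tetraenoic acid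
Conditions: Pd2(dba)3 (5 mol %), AsPh3 (40 mol %), DMF, rt, dark
Reagents that add atoms: none
Why: Stille coupling joins the vinyl iodide and vinylstannane with retention at both alkenes under neutral conditions that tolerate the free acid, the β-hydroxy ketone and the tertiary allylic alcohol.

Step 22
Reactants: 34 (2E,4Z,6E,8E,10R,11S)-10-[(tert-butyldimethylsilyl)oxy]-12-{[(1S,3S,7R,8R,8aS)-7-hydroxy-8-(3-hydroxypropanoyl)-3,7,8-trimethyl-1,2,3,7,8,8a-hexahydronaphthalen-1-yl]oxy}-5,9,11-trimethyl-12-oxododeca-2,4,6,8-tetraenoic acid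
Product: 35 calbistrin D
Conditions: HF·pyridine, pyridine, THF, 0 °C → rt
Reagents that add atoms: none
Why: Buffered fluoride desilylation removes the last TBS ether without base (no retro-aldol or β-elimination) and without strong acid (no ionisation of the dienyl carbinol).

## Compound list

1 | dimethyl malonate | COC(=O)CC(=O)OC | starting material
2 | (E)-but-2-en-1-yl methyl carbonate | C/C=C/COC(=O)OC | starting material
3 | dimethyl 2-[(2R)-but-3-en-2-yl]malonate | C=C[C@@H](C)C(C(=O)OC)C(=O)OC | intermediate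
4 | methyl (3S)-3-methylpent-4-enoate | C=C[C@@H](C)CC(=O)OC | intermediate
5 | (3S)-3-methylpent-4-enal | C=C[C@@H](C)CC=O | intermediate
6 | (4S)-4-benzyl-3-propanoyl-1,3-oxazolidin-2-one | CCC(=O)N1[C@@H](Cc2ccccc2)COC1=O | starting material
7 | 3-(trimethylsilyl)prop-2-ynal | C[Si](C)(C)C#CC=O | starting material
8 | (4S)-4-benzyl-3-[(2S,3S)-3-hydroxy-2-methyl-5-(trimethylsilyl)pent-4-ynoyl]-1,3-oxazolidin-2-one | C[Si](C)(C)C#C[C@@H](O)[C@H](C)C(=O)N1[C@@H](Cc2ccccc2)COC1=O | intermediate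
9 | (4S)-4-benzyl-3-[(2S,3S)-2-methyl-3-(methylsulfonyloxy)-5-(trimethylsilyl)pent-4-ynoyl]-1,3-oxazolidin-2-one | C[Si](C)(C)C#C[C@@H](OS(C)(=O)=O)[C@H](C)C(=O)N1[C@@H](Cc2ccccc2)COC1=O | intermediate
10 | (4S)-4-benzyl-3-[(2S,3R,4S,6S)-4-hydroxy-2,6-dimethyl-3-[(trimethylsilyl)ethynyl]oct-7-enoyl]-1,3-oxazolidin-2-one | C[Si](C)(C)C#C[C@H]([C@@H](O)C[C@H](C)C=C)[C@H](C)C(=O)N1[C@@H](Cc2ccccc2)COC1=O | intermediate (not isolated)
11 | (3S,4R,5S)-3-methyl-5-[(2S)-2-methylbut-3-en-1-yl]-4-[(trimethylsilyl)ethynyl]oxolan-2-one | C[Si](C)(C)C#C[C@H]1[C@H](C)C(=O)O[C@H]1C[C@H](C)C=C | intermediate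
12 | (3R,4R,5S)-3-acetyl-3-methyl-5-[(2S)-2-methylbut-3-en-1-yl]-4-[(trimethylsilyl)ethynyl]oxolan-2-one | C[Si](C)(C)C#C[C@H]1[C@](C)(C(C)=O)C(=O)O[C@H]1C[C@H](C)C=C | intermediate
13 | (3R,4R,5S)-3-[(2R)-2-hydroxybut-3-en-2-yl]-3-methyl-5-[(2S)-2-methylbut-3-en-1-yl]-4-[(trimethylsilyl)ethynyl]oxolan-2-one | C[Si](C)(C)C#C[C@H]1[C@](C)([C@](C)(O)C=C)C(=O)O[C@H]1C[C@H](C)C=C | intermediate (not isolated)
14 | (3R,4S,5S)-4-ethynyl-3-[(2R)-2-hydroxybut-3-en-2-yl]-3-methyl-5-[(2S)-2-methylbut-3-en-1-yl]oxolan-2-one | C#C[C@H]1[C@](C)([C@](C)(O)C=C)C(=O)O[C@H]1C[C@H](C)C=C | intermediate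
15 | (3R,4S,5S,7S)-4-ethynyl-5-hydroxy-3-[(2R)-2-hydroxybut-3-en-2-yl]-3,7-dimethylnon-8-en-2-one (in equilibrium with its lactol) | C#C[C@H]([C@@H](O)C[C@H](C)C=C)[C@@](C)(C(C)=O)[C@](C)(O)C=C | intermediate
16 | prop-2-yn-1-ol | C#CCO | starting material
17 | (2E)-3-iodo-2-methylprop-2-en-1-ol | C/C(=C\I)CO | intermediate
18 | (2E)-3-iodo-2-methylprop-2-enal | C/C(=C\I)C=O | intermediate
19 | (4R)-4-benzyl-3-propanoyl-1,3-oxazolidin-2-one | CCC(=O)N1[C@H](Cc2ccccc2)COC1=O | starting material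
20 | (4R)-4-benzyl-3-[(2S,3R,4E)-5-iodo-2,4-dimethyl-3-(trimethylsilyloxy)pent-4-enoyl]-1,3-oxazolidin-2-one | I/C=C(\C)[C@H](O[Si](C)(C)C)[C@H](C)C(=O)N1[C@H](Cc2ccccc2)COC1=O | intermediate (not isolated)
21 | (4R)-4-benzyl-3-[(2S,3R,4E)-3-hydroxy-5-iodo-2,4-dimethylpent-4-enoyl]-1,3-oxazolidin-2-one | I/C=C(\C)[C@H](O)[C@H](C)C(=O)N1[C@H](Cc2ccccc2)COC1=O | intermediate
22 | (4R)-4-benzyl-3-[(2S,3R,4E)-3-[(tert-butyldimethylsilyl)oxy]-5-iodo-2,4-dimethylpent-4-enoyl]-1,3-oxazolidin-2-one | I/C=C(\C)[C@H](O[Si](C)(C)C(C)(C)C)[C@H](C)C(=O)N1[C@H](Cc2ccccc2)COC1=O | intermediate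
23 | (2S,3R,4E)-3-[(tert-butyldimethylsilyl)oxy]-5-iodo-2,4-dimethylpent-4-enoic acid | I/C=C(\C)[C@H](O[Si](C)(C)C(C)(C)C)[C@H](C)C(=O)O | intermediate
24 | mixed anhydride of 23 with 2,4,6-trichlorobenzoic acid | I/C=C(\C)[C@H](O[Si](C)(C)C(C)(C)C)[C@H](C)C(=O)OC(=O)c1c(Cl)cc(Cl)cc1Cl | intermediate (not isolated)
25 | (3R,4S,5S,7S)-4-ethynyl-3-[(2R)-2-hydroxybut-3-en-2-yl]-3,7-dimethyl-2-oxonon-8-en-5-yl (2S,3R,4E)-3-[(tert-butyldimethylsilyl)oxy]-5-iodo-2,4-dimethylpent-4-enoate | C#C[C@H]([C@@H](OC(=O)[C@@H](C)[C@@H](O[Si](C)(C)C(C)(C)C)/C(C)=C/I)C[C@H](C)C=C)[C@@](C)(C(C)=O)[C@](C)(O)C=C | intermediate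
26 | bis(trimethylsilyl) derivative of 25 (TMS enol ether of the methyl ketone, tertiary O-TMS ether) | C#C[C@H]([C@@H](OC(=O)[C@@H](C)[C@@H](O[Si](C)(C)C(C)(C)C)/C(C)=C/I)C[C@H](C)C=C)[C@@](C)(C(=C)O[Si](C)(C)C)[C@](C)(O[Si](C)(C)C)C=C | intermediate (not isolated)
27 | (4R,5S,6S,8S)-5-ethynyl-1-hydroxy-4-[(2R)-2-hydroxybut-3-en-2-yl]-4,8-dimethyl-3-oxodec-9-en-6-yl (2S,3R,4E)-3-[(tert-butyldimethylsilyl)oxy]-5-iodo-2,4-dimethylpent-4-enoate | C#C[C@H]([C@@H](OC(=O)[C@@H](C)[C@@H](O[Si](C)(C)C(C)(C)C)/C(C)=C/I)C[C@H](C)C=C)[C@@](C)(C(=O)CCO)[C@](C)(O)C=C | intermediate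
28 | (1S,3S,7R,8R,8aS)-7-hydroxy-8-(3-hydroxypropanoyl)-3,7,8-trimethyl-1,2,3,7,8,8a-hexahydronaphthalen-1-yl (2S,3R,4E)-3-[(tert-butyldimethylsilyl)oxy]-5-iodo-2,4-dimethylpent-4-enoate | I/C=C(\C)[C@H](O[Si](C)(C)C(C)(C)C)[C@H](C)C(=O)O[C@H]1C[C@H](C)C=C2C=C[C@@](C)(O)[C@](C)(C(=O)CCO)[C@H]21 | intermediate
29 | (2Z)-3-methylpent-2-en-4-yn-1-ol | C/C(=C/CO)C#C | starting material
30 | (2Z,4E)-3-methyl-5-(tributylstannyl)penta-2,4-dien-1-ol | CC(=C/CO)/C=C/[Sn](CCCC)(CCCC)CCCC | intermediate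
31 | (2Z,4E)-3-methyl-5-(tributylstannyl)penta-2,4-dienal | CC(=C/C=O)/C=C/[Sn](CCCC)(CCCC)CCCC | intermediate
32 | 2-(diethoxyphosphoryl)acetic acid | CCOP(=O)(CC(=O)O)OCC | starting material
33 | (2E,4Z,6E)-5-methyl-7-(tributylstannyl)hepta-2,4,6-trienoic acid | CC(=C/C=C/C(=O)O)/C=C/[Sn](CCCC)(CCCC)CCCC | intermediate
34 | (2E,4Z,6E,8E,10R,11S)-10-[(tert-butyldimethylsilyl)oxy]-12-{[(1S,3S,7R,8R,8aS)-7-hydroxy-8-(3-hydroxypropanoyl)-3,7,8-trimethyl-1,2,3,7,8,8a-hexahydronaphthalen-1-yl]oxy}-5,9,11-trimethyl-12-oxododeca-2,4,6,8-tetraenoic acid | CC(=C/C=C/C(=O)O)/C=C/C=C(\C)[C@H](O[Si](C)(C)C(C)(C)C)[C@H](C)C(=O)O[C@H]1C[C@H](C)C=C2C=C[C@@](C)(O)[C@](C)(C(=O)CCO)[C@H]21 | intermediate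
35 | calbistrin D, (2E,4Z,6E,8E,10R,11S)-10-hydroxy-12-{[(1S,3S,7R,8R,8aS)-7-hydroxy-8-(3-hydroxypropanoyl)-3,7,8-trimethyl-1,2,3,7,8,8a-hexahydronaphthalen-1-yl]oxy}-5,9,11-trimethyl-12-oxododeca-2,4,6,8-tetraenoic acid | CC(=C/C=C/C(=O)O)/C=C/C=C(\C)[C@H](O)[C@H](C)C(=O)O[C@H]1C[C@H](C)C=C2C=C[C@@](C)(O)[C@](C)(C(=O)CCO)[C@H]21 | target

## Step count and risks

Total step count: 22.
Longest linear sequence: 12 steps (steps 1–3, 6–9, 15–17, 21, 22).

Most likely to fail, 1: step 17 (metathesis cascade). If ruthenium initiates at the hindered vinyl carbinol, a five/seven-membered ring pair would result, and closure of ring B between two adjacent fully substituted carbons may stall at the vinylcyclohexene stage. The fallback sets out from 27 and separates the alkyne step from ring closure. Cross enyne metathesis with ethylene (Grubbs II, ethylene 3–5 atm, CH2Cl2, rt) converts the alkyne into the isolable 2-substituted buta-1,3-diene, the tetraene (4R,5S,6S,8S)-5-(buta-1,3-dien-2-yl)-1-hydroxy-4-[(2R)-2-hydroxybut-3-en-2-yl]-4,8-dimethyl-3-oxodec-9-en-6-yl ester F1. A separate double ring-closing metathesis (Schrock molybdenum alkylidene or Hoveyda–Grubbs II, refluxing toluene with argon purge) then pairs the 1,1-disubstituted diene end with the unhindered vinyl group and the monosubstituted end with the vinyl carbinol, again closing both rings in one operation. It comes back to the route at 28.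

Most likely to fail, 2: step 6 (Marshall propargylation with a mesylate bearing a branched acyl-oxazolidinone arm). The allenylzinc may form poorly or add with low anti selectivity. The fallback sets out from 7 and 5 and builds the lactone by 2-(alkoxycarbonyl)allylation instead. Morita–Baylis–Hillman reaction of 7 with methyl acrylate (DABCO) gives methyl 2-[1-hydroxy-3-(trimethylsilyl)prop-2-yn-1-yl]prop-2-enoate F2. PBr3 converts it with allylic transposition into methyl (2Z)-2-(bromomethyl)-5-(trimethylsilyl)pent-2-en-4-ynoate F3. Indium-mediated addition of F3 to 5 (chelated chair, syn-selective) gives methyl (3R,4S,6S)-4-hydroxy-6-methyl-2-methylidene-3-[(trimethylsilyl)ethynyl]oct-7-enoate F4, which lactonises with catalytic TsOH to the cis lactone (4R,5S)-3-methylidene-5-[(2S)-2-methylbut-3-en-1-yl]-4-[(trimethylsilyl)ethynyl]oxolan-2-one F5. The facial sense relative to the remote methyl centre is not substrate-controlled, so a chiral In(III)–PYBOX promoter is used or the two cis diastereomers are separated. L-Selectride conjugate reduction of F5 gives the same lactone enolate as in step 7, and trapping with acetyl chloride comes back to the route at 12.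

Most likely to fail, 3: step 8 (facial selectivity of the chelation-controlled vinyl addition). The preference for attack past the methyl group and not past the ring carbon may be small or reversed. The fallback sets out from 11 and introduces the two carbinol substituents in the opposite order. Aldol reaction of the lactone enolate (LDA, −78 °C) with acrolein gives (3R,4R,5S)-3-(1-hydroxyprop-2-en-1-yl)-3-methyl-5-[(2S)-2-methylbut-3-en-1-yl]-4-[(trimethylsilyl)ethynyl]oxolan-2-one F6 as a carbinol mixture. Dess–Martin oxidation gives the acryloyl lactone (3R,4R,5S)-3-methyl-5-[(2S)-2-methylbut-3-en-1-yl]-3-(prop-2-enoyl)-4-[(trimethylsilyl)ethynyl]oxolan-2-one F7. MeMgBr/MgBr2 then adds methyl through the same chelate, so that a reversed facial preference now delivers the required carbinol. It comes back to the route at 13.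

## Further compounds

F1 | step 17 | (4R,5S,6S,8S)-5-(buta-1,3-dien-2-yl)-1-hydroxy-4-[(2R)-2-hydroxybut-3-en-2-yl]-4,8-dimethyl-3-oxodec-9-en-6-yl (2S,3R,4E)-3-[(tert-butyldimethylsilyl)oxy]-5-iodo-2,4-dimethylpent-4-enoate | C=CC(=C)[C@H]([C@@H](OC(=O)[C@@H](C)[C@@H](O[Si](C)(C)C(C)(C)C)/C(C)=C/I)C[C@H](C)C=C)[C@@](C)(C(=O)CCO)[C@](C)(O)C=C
F2 | step 6 | methyl 2-[1-hydroxy-3-(trimethylsilyl)prop-2-yn-1-yl]prop-2-enoate (racemic) | C=C(C(=O)OC)C(O)C#C[Si](C)(C)C
F3 | step 6 | methyl (2Z)-2-(bromomethyl)-5-(trimethylsilyl)pent-2-en-4-ynoate | COC(=O)/C(CBr)=C/C#C[Si](C)(C)C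
F4 | step 6 | methyl (3R,4S,6S)-4-hydroxy-6-methyl-2-methylidene-3-[(trimethylsilyl)ethynyl]oct-7-enoate | C=C(C(=O)OC)[C@H](C#C[Si](C)(C)C)[C@@H](O)C[C@H](C)C=C
F5 | step 6 | (4R,5S)-3-methylidene-5-[(2S)-2-methylbut-3-en-1-yl]-4-[(trimethylsilyl)ethynyl]oxolan-2-one | C[Si](C)(C)C#C[C@H]1C(=C)C(=O)O[C@H]1C[C@H](C)C=C
F6 | step 8 | (3R,4R,5S)-3-(1-hydroxyprop-2-en-1-yl)-3-methyl-5-[(2S)-2-methylbut-3-en-1-yl]-4-[(trimethylsilyl)ethynyl]oxolan-2-one (carbinol epimers) | C[Si](C)(C)C#C[C@H]1[C@](C)(C(O)C=C)C(=O)O[C@H]1C[C@H](C)C=C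
F7 | step 8 | (3R,4R,5S)-3-methyl-5-[(2S)-2-methylbut-3-en-1-yl]-3-(prop-2-enoyl)-4-[(trimethylsilyl)ethynyl]oxolan-2-one | C[Si](C)(C)C#C[C@H]1[C@](C)(C(=O)C=C)C(=O)O[C@H]1C[C@H](C)C=C
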